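The cyclohexane ring of the quinate core is disconnected at C2–C3. The key step exploits the 1,3-relationship between the C3 carbinol and the quaternary C1 across the C2 methylene of the six-membered carbocycle: a Lewis-acid type 2 carbonyl-ene cyclisation of a C3 aldehyde onto an isopropenyl group forms the C2–C3 bond, the ring and the axial C3 hydroxyl in one operation and leaves an exocyclic methylene at C1 as the latent hydroxyl and carboxyl. The precursor is a D-threitol-derived trans-dioxolane carrying O4 and O5, a formyl group (C3) and a 2-methylallyl chain (C6, C1, C2). Directed epoxidation, oxidation, staged galloylation and hydrogenolysis complete the synthesis.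

Key step: step 6

Assumption: the target is read as 3,4,5-tri-O-galloyl-(−)-quinic acid. Quinic acid numbering is used for all ring compounds: C1 is quaternary; O1, O3 and O4 lie on one ring face with O1 and O3 axial; O5 and the carboxyl lie on the other face. The D-threitol acetonide 1 is taken as a purchasable chiral-pool diol.

Step 1
Reactants: 1 (−)-2,3-O-isopropylidene-D-threitol [(4R,5R)-2,2-dimethyl-1,3-dioxolane-4,5-diyldimethanol]
Product: 2 [(4R,5R)-5-({[tert-butyl(dimethyl)silyl]oxy}methyl)-2,2-dimethyl-1,3-dioxolan-4-yl]methanol
Conditions: NaH (1.0 equiv), THF, 0 °C to rt; then TBSCl (1.0 equiv), rt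
Reagents that add atoms: tert-butyldimethylsilyl chloride, CC(C)(C)[Si](C)(C)Cl
Why: O-silylation of the monosodium alkoxide (Williamson-type silyl ether formation), in which the two hydroxymethyl groups of the C2-symmetric diol are equivalent and the monoalkoxide precipitates, so monoprotection needs no regiocontrol and leaves both stereocentres untouched.

Step 2
Reactants: 2 mono-TBS ether
Product: 3 [(4R,5R)-5-({[tert-butyl(dimethyl)silyl]oxy}methyl)-2,2-dimethyl-1,3-dioxolan-4-yl]methyl trifluoromethanesulfonate
Conditions: Tf2O, pyridine, CH2Cl2, −20 °C to 0 °C; short silica plug, used at once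
Reagents that add atoms: trifluoromethanesulfonic anhydride, O=S(=O)(OS(=O)(=O)C(F)(F)F)C(F)(F)F
Why: Sulfonylation of the primary alcohol to a triflate, chosen because a β-oxygenated primary carbon is displaced by organocopper reagents only from a very good leaving group; the silyl ether and the acetonide tolerate pyridine-buffered Tf2O at low temperature.

Step 3
Reactants: 3 triflate; 4 isopropenylmagnesium bromide (prop-1-en-2-ylmagnesium bromide, THF solution)
Product: 5 tert-butyl(dimethyl){[(4R,5R)-2,2-dimethyl-5-(2-methylprop-2-en-1-yl)-1,3-dioxolan-4-yl]methoxy}silane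
Conditions: 4 (2.5 equiv), CuI (10 mol %), THF, −40 °C to 0 °C
Reagents that add atoms: none
Why: Copper-catalysed Grignard cross-coupling (SN2 displacement of the primary triflate by the alkenylcuprate formed in situ), which attaches the isopropenyl unit to a non-stereogenic CH2 and leaves the adjacent stereocentre untouched.

Step 4
Reactants: 5 silyl ether
Product: 6 [(4R,5R)-2,2-dimethyl-5-(2-methylprop-2-en-1-yl)-1,3-dioxolan-4-yl]methanol
Conditions: TBAF (1.1 equiv), THF, 0 °C to rt
Reagents that add atoms: none
Why: Fluoride-induced desilylation driven by Si–F bond formation; the acetonide and the 1,1-disubstituted alkene are inert to fluoride.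

Step 5
Reactants: 6 primary alcohol
Product: 7 (4S,5R)-2,2-dimethyl-5-(2-methylprop-2-en-1-yl)-1,3-dioxolane-4-carbaldehyde (trans)
Conditions: Dess–Martin periodinane (1.2 equiv), pyridine, CH2Cl2, 0 °C to rt; used without chromatography
Reagents that add atoms: none
Why: Dess–Martin oxidation under buffered, non-basic conditions should stop at the aldehyde without epimerising the α-alkoxy centre (whose trans arrangement is in any case the more stable one) and without touching the alkene.

Step 6
Reactants: 7 trans-dioxolane aldehyde
Product: 8 (3aR,4R,7aR)-2,2-dimethyl-6-methylidenehexahydro-1,3-benzodioxol-4-ol (4,5-O-isopropylidene-1-methylidenecyclohexane-3,4,5-triol; C3 hydroxyl axial and cis to O4)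
Conditions: Me2AlCl (1.5 equiv, 1 M in hexanes), CH2Cl2, −78 °C to −20 °C; aq. KNaC4H4O6 work-up
Reagents that add atoms: none
Why: Me2AlCl activates the aldehyde, the terminal alkene carbon (future C2) attacks the carbonyl carbon (C3) and a hydrogen of the allylic methyl group passes to the carbonyl oxygen through a six-membered, concerted but asynchronous ene array, after which the aluminium alkoxide loses methane and is thereby protected from proton-induced isomerisation. The closest known reaction type is the Me2AlCl-promoted type 2 carbonyl-ene cyclisation of 5-methylhex-5-enals to 3-methylenecyclohexanols. The cyclohexane ring closes in a chair by 6-exo-trig attack on the carbonyl group, with the alkene lying inside the new ring. The only new stereocentre, C3, is controlled by the trans-dioxolane: it fixes the chair with O4 and O5 equatorial, C2 must then bond anti to the C4–O4 bond (a Felkin–Anh arrangement enforced by the ring), and the hydrogen shift is possible only when the carbonyl oxygen is axial and within reach of the methyl group, which places the hydroxyl axial and cis to O4. The step needs ene closure to win over methyl transfer from aluminium and needs the exocyclic instead of an endocyclic alkene; low temperature and the weakly basic dioxolane oxygens (little chelation) serve the first, and the fact that the axial oxygen can reach the methyl hydrogens but not those of C6 secures the second.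

Step 7
Reactants: 8 homoallylic alcohol
Product: 9 C1 spiro-epoxide of 8 (oxirane spiro-fused at C1; epoxide oxygen axial and cis to the C3 hydroxyl; epoxide CH2 equatorial; C1 S)
Conditions: VO(acac)2 (5 mol %), t-BuOOH (1.5 equiv, in decane), CH2Cl2, 0 °C to rt
Reagents that add atoms: tert-butyl hydroperoxide, CC(C)(C)OO
Why: Hydroxyl-directed vanadium-catalysed epoxidation of a homoallylic alcohol, in which the axial C3 alkoxide binds the pentavalent vanadium peroxide and delivers oxygen to the alkene face it occupies, so the epoxide oxygen at the new stereocentre C1 should be axial and cis to O3.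

Step 8
Reactants: 9 spiro-epoxide
Product: 10 (1S,3R,4R,5R)-1-(hydroxymethyl)-4,5-O-isopropylidenecyclohexane-1,3,4,5-tetrol
Conditions: KOH (2 M aq), DMSO, 90 °C
Reagents that add atoms: water (attacking as hydroxide), O
Why: Base-mediated epoxide hydrolysis by SN2 attack of hydroxide at the unhindered epoxide CH2, so the C1–O bond is never broken and C1 keeps its configuration; the acetonide is stable to base and the cis-disposed O3 cannot reach the back side of either epoxide carbon.

Step 9
Reactants: 10 triol
Product: 12 4,5-O-isopropylidenequinic acid [(1S,3R,4R,5R)-1,3-dihydroxy-4,5-(isopropylidenedioxy)cyclohexane-1-carboxylic acid], via hydroxy aldehyde 11 (not isolated)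
Conditions: (2,2,6,6-tetramethylpiperidin-1-yl)oxyl (TEMPO, 10 mol %), NaOCl (5 mol %), NaClO2 (2.0 equiv), MeCN–phosphate buffer (pH 6.7), 35 °C; then pH 4, 0 °C, extraction
Reagents that add atoms: sodium chlorite, [Na+].[O-]Cl=O
Why: Nitroxyl-catalysed (oxoammonium) oxidation of the primary alcohol to aldehyde 11 followed in the same flask by chlorite (Pinnick-type) oxidation to the acid; the oxoammonium salt discriminates the primary hydroxyl from the hindered axial secondary and the tertiary one, and the near-neutral buffer preserves the acetonide.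

Step 10
Reactants: 12 hydroxy acid
Product: 13 benzyl 4,5-O-isopropylidenequinate [benzyl (1S,3R,4R,5R)-1,3-dihydroxy-4,5-(isopropylidenedioxy)cyclohexane-1-carboxylate]
Conditions: BnBr (1.2 equiv), KHCO3, DMF, rt
Reagents that add atoms: benzyl bromide, BrCc1ccccc1
Why: SN2 O-alkylation of the potassium carboxylate with benzyl bromide; bicarbonate is too weak to deprotonate the hydroxyls, and the trans-acetonide, which cannot ring-flip, rules out lactonisation.

Step 11
Reactants: 13 benzyl ester acetonide; 14 3,4,5-tris(benzyloxy)benzoic acid
Product: 15 benzyl 3-O-[3,4,5-tris(benzyloxy)benzoyl]-4,5-O-isopropylidenequinate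
Conditions: 14 (1.2 equiv), DCC (1.3 equiv), 4-(dimethylamino)pyridine (DMAP, 0.3 equiv), CH2Cl2, 0 °C to rt
Reagents that add atoms: none
Why: Steglich esterification (carbodiimide activation, acyl transfer through the N-acylpyridinium ion) at the axial C3 hydroxyl, the only secondary hydroxyl present, since O4 and O5 are locked in the acetonide and the tertiary O1 hydroxyl beside the ester is too hindered to compete; no stereocentre is touched.

Step 12
Reactants: 15 3-O-acyl acetonide
Product: 16 benzyl 3-O-[3,4,5-tris(benzyloxy)benzoyl]quinate (O4 and O5 free)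
Conditions: AcOH–H2O–THF (4:1:1), 45 °C
Reagents that add atoms: none
Why: Acid-catalysed acetal hydrolysis, which should be fast for the strained trans-fused dioxolane, under conditions mild enough to leave the aryl ester, the benzyl ester and the benzyl ethers intact and to keep acyl migration from O3 to O4 slow.

Step 13
Reactants: 16 3-O-acyl diol; 14 3,4,5-tris(benzyloxy)benzoic acid
Product: 17 benzyl 3,5-bis-O-[3,4,5-tris(benzyloxy)benzoyl]quinate (O4 free)
Conditions: 14 (1.05 equiv), DCC (1.1 equiv), DMAP (0.2 equiv), CH2Cl2, −10 °C to 0 °C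
Reagents that add atoms: none
Why: Steglich esterification with about one equivalent of acid, expected at the equatorial O5 hydroxyl, which is flanked by the C6 methylene, in preference to O4, which lies between the axial C3 ester and O5; site selectivity is not critical, because a regioisomeric diester or any triester formed here leads to the same compound in the next step.

Step 14
Reactants: 17 3,5-diester; 14 3,4,5-tris(benzyloxy)benzoic acid
Product: 18 benzyl 3,4,5-tris-O-[3,4,5-tris(benzyloxy)benzoyl]quinate (C1 hydroxyl free)
Conditions: 14 (1.5 equiv), DCC (1.6 equiv), DMAP (0.5 equiv), DMAP·HCl (0.5 equiv), CH2Cl2, rt to 35 °C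
Reagents that add atoms: none
Why: Steglich esterification of the last secondary hydroxyl, O4, under Keck conditions, in which DMAP·HCl keeps the O-acylisourea from rearranging to the N-acylurea while the slower attack of the flanked hydroxyl takes place; the tertiary O1 hydroxyl should remain free.

Step 15
Reactants: 18 perbenzylated tris-ester
Product: 19 3,4,5-tri-O-galloyl-(−)-quinic acid
Conditions: H2 (1 atm), 10% Pd/C, THF–MeOH (1:1), rt
Reagents that add atoms: none
Why: Heterogeneous catalytic hydrogenolysis cleaves the nine benzyl aryl ethers and the benzyl ester in one operation under neutral conditions, which avoids galloyl migration and leaves the aryl esters and all four stereocentres untouched.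

Compound list

1 | (−)-2,3-O-isopropylidene-D-threitol, (4R,5R)-2,2-dimethyl-1,3-dioxolane-4,5-diyldimethanol | OC[C@H]1OC(C)(C)O[C@@H]1CO | starting material
2 | [(4R,5R)-5-({[tert-butyl(dimethyl)silyl]oxy}methyl)-2,2-dimethyl-1,3-dioxolan-4-yl]methanol | CC(C)(C)[Si](C)(C)OC[C@H]1OC(C)(C)O[C@@H]1CO | intermediate
3 | [(4R,5R)-5-({[tert-butyl(dimethyl)silyl]oxy}methyl)-2,2-dimethyl-1,3-dioxolan-4-yl]methyl trifluoromethanesulfonate | CC(C)(C)[Si](C)(C)OC[C@H]1OC(C)(C)O[C@@H]1COS(=O)(=O)C(F)(F)F | intermediate
4 | isopropenylmagnesium bromide (prop-1-en-2-ylmagnesium bromide) | CC(=C)[Mg]Br | starting material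
5 | tert-butyl(dimethyl){[(4R,5R)-2,2-dimethyl-5-(2-methylprop-2-en-1-yl)-1,3-dioxolan-4-yl]methoxy}silane | CC(C)(C)[Si](C)(C)OC[C@H]1OC(C)(C)O[C@@H]1CC(C)=C | intermediate
6 | [(4R,5R)-2,2-dimethyl-5-(2-methylprop-2-en-1-yl)-1,3-dioxolan-4-yl]methanol | OC[C@H]1OC(C)(C)O[C@@H]1CC(C)=C | intermediate
7 | (4S,5R)-2,2-dimethyl-5-(2-methylprop-2-en-1-yl)-1,3-dioxolane-4-carbaldehyde (trans; key-step precursor) | O=C[C@H]1OC(C)(C)O[C@@H]1CC(C)=C | intermediate
8 | (3aR,4R,7aR)-2,2-dimethyl-6-methylidenehexahydro-1,3-benzodioxol-4-ol; 4,5-O-isopropylidene-1-methylidenecyclohexane-3,4,5-triol with the C3 hydroxyl axial and cis to O4 (key-step product) | CC1(C)O[C@@H]2CC(=C)C[C@@H](O)[C@H]2O1 | intermediate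
9 | C1 spiro-epoxide of 8; epoxide oxygen axial at C1 and cis to the C3 hydroxyl, epoxide CH2 equatorial (C1 S) | CC1(C)O[C@@H]2C[C@]3(CO3)C[C@@H](O)[C@H]2O1 | intermediate
10 | (1S,3R,4R,5R)-1-(hydroxymethyl)-4,5-O-isopropylidenecyclohexane-1,3,4,5-tetrol | CC1(C)O[C@@H]2C[C@](O)(CO)C[C@@H](O)[C@H]2O1 | intermediate
11 | hydroxy aldehyde, (1S,3R,4R,5R)-1,3-dihydroxy-4,5-(isopropylidenedioxy)cyclohexane-1-carbaldehyde | CC1(C)O[C@@H]2C[C@](O)(C=O)C[C@@H](O)[C@H]2O1 | intermediate
12 | 4,5-O-isopropylidenequinic acid, (1S,3R,4R,5R)-1,3-dihydroxy-4,5-(isopropylidenedioxy)cyclohexane-1-carboxylic acid | CC1(C)O[C@@H]2C[C@](O)(C(=O)O)C[C@@H](O)[C@H]2O1 | intermediate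
13 | benzyl 4,5-O-isopropylidenequinate | CC1(C)O[C@@H]2C[C@](O)(C(=O)OCc3ccccc3)C[C@@H](O)[C@H]2O1 | intermediate
14 | 3,4,5-tris(benzyloxy)benzoic acid | OC(=O)c1cc(OCc2ccccc2)c(OCc2ccccc2)c(OCc2ccccc2)c1 | starting material
15 | benzyl 3-O-[3,4,5-tris(benzyloxy)benzoyl]-4,5-O-isopropylidenequinate | CC1(C)O[C@@H]2C[C@](O)(C(=O)OCc3ccccc3)C[C@@H](OC(=O)c3cc(OCc4ccccc4)c(OCc4ccccc4)c(OCc4ccccc4)c3)[C@H]2O1 | intermediate
16 | benzyl 3-O-[3,4,5-tris(benzyloxy)benzoyl]quinate (O4 and O5 free) | O[C@@H]1C[C@](O)(C(=O)OCc2ccccc2)C[C@@H](OC(=O)c2cc(OCc3ccccc3)c(OCc3ccccc3)c(OCc3ccccc3)c2)[C@H]1O | intermediate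
17 | benzyl 3,5-bis-O-[3,4,5-tris(benzyloxy)benzoyl]quinate (O4 free) | O=C(O[C@@H]1C[C@](O)(C(=O)OCc2ccccc2)C[C@@H](OC(=O)c2cc(OCc3ccccc3)c(OCc3ccccc3)c(OCc3ccccc3)c2)[C@H]1O)c1cc(OCc2ccccc2)c(OCc2ccccc2)c(OCc2ccccc2)c1 | intermediate
18 | benzyl 3,4,5-tris-O-[3,4,5-tris(benzyloxy)benzoyl]quinate (C1 hydroxyl free) | O=C(O[C@@H]1C[C@](O)(C(=O)OCc2ccccc2)C[C@@H](OC(=O)c2cc(OCc3ccccc3)c(OCc3ccccc3)c(OCc3ccccc3)c2)[C@H]1OC(=O)c1cc(OCc2ccccc2)c(OCc2ccccc2)c(OCc2ccccc2)c1)c1cc(OCc2ccccc2)c(OCc2ccccc2)c(OCc2ccccc2)c1 | intermediate
19 | 3,4,5-tri-O-galloyl-(−)-quinic acid | O=C(O[C@@H]1C[C@](O)(C(=O)O)C[C@@H](OC(=O)c2cc(O)c(O)c(O)c2)[C@H]1OC(=O)c1cc(O)c(O)c(O)c1)c1cc(O)c(O)c(O)c1 | target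

Total step count: 15. Longest linear sequence: 15 steps (1 to 19).

Steps most likely to fail

Step 6 (ene closure). Methyl transfer from aluminium to the activated aldehyde, chloride capture of the developing tertiary cation or Lewis-acid opening of the dioxolane could outrun the strained trans-fused closure. The fallback replaces the ene reaction by an intramolecular Hosomi–Sakurai allylation, in which a far more nucleophilic allylsilane closes the same C2–C3 bond under a non-alkylating Lewis acid. It sets out from triflate 3, which would be coupled under the conditions of step 3 with [1-(trimethylsilylmethyl)ethenyl]magnesium bromide F1 (from commercial 2-bromo-3-(trimethylsilyl)propene and magnesium in THF) to give the allylsilane silyl ether F2. TBAF buffered with AcOH in THF at 0 °C should release the allylsilane alcohol F3, and Dess–Martin oxidation should give the allylsilane aldehyde F4. BF3·OEt2 in CH2Cl2 at −78 °C would then trigger attack of the allylsilane terminus on the aldehyde with loss of the trimethylsilyl group, which generates the exocyclic methylene directly and comes back to the route at 8. The same chair, with C2 bonding anti to the C4–O4 bond, is expected to place the hydroxyl axial; the C3 configuration would have to be confirmed before going on.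

Step 7 (directed epoxidation). Direction by the homoallylic hydroxyl may be too weak, so that oxygen is also delivered from the face anti to O3, and the Lewis-acidic vanadium may open the acid-labile spiro-epoxide. The fallback forms the C1–O bond by intramolecular delivery from O3 through an iodocarbonate cyclisation. From 8, Boc2O and DMAP in MeCN would give the tert-butyl carbonate F5. IBr in toluene–CH2Cl2 at −78 °C should give the bridged iodo carbonate F6, in which the carbonate oxygen has attacked C1 of the iodonium ion from the face of O3 (6-exo closure with loss of the tert-butyl group), so that O1 is necessarily cis to O3. K2CO3 in MeOH would cleave the carbonate and let the tertiary alkoxide displace iodide, which comes back to the route at epoxide 9.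

Step 14 (esterification of the flanked O4 hydroxyl). Attack of the C4 hydroxyl, which sits between the axial C3 ester and the C5 ester, on the bulky O-acylisourea may stall, so that rearrangement to the N-acylurea consumes the acid, while forcing conditions invite acyl migration and acylation of the tertiary O1. The fallback gives up both the carbodiimide activation and the staging. It sets out from diol 16. Acid 14 would be converted with (COCl)2 and catalytic DMF in CH2Cl2 into 3,4,5-tris(benzyloxy)benzoyl chloride F7. Treating 16 with an excess of this smaller and more electrophilic acyl donor, pyridine and DMAP in CH2Cl2 at 0 °C to rt should esterify O5 and O4 in one operation, so that part of the O4 acylation takes place before O5 is encumbered. This bypasses 17 and comes back to the route at 18.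

Further compounds

F1 | step 6 | [1-(trimethylsilylmethyl)ethenyl]magnesium bromide | C=C([Mg]Br)C[Si](C)(C)C
F2 | step 6 | allylsilane silyl ether, TBS ether of the (4R,5R)-dioxolane methanol bearing a 2-[(trimethylsilyl)methyl]prop-2-en-1-yl chain | CC(C)(C)[Si](C)(C)OC[C@H]1OC(C)(C)O[C@@H]1CC(=C)C[Si](C)(C)C
F3 | step 6 | allylsilane alcohol, [(4R,5R)-2,2-dimethyl-5-{2-[(trimethylsilyl)methyl]prop-2-en-1-yl}-1,3-dioxolan-4-yl]methanol | OC[C@H]1OC(C)(C)O[C@@H]1CC(=C)C[Si](C)(C)C
F4 | step 6 | allylsilane aldehyde, (4S,5R)-2,2-dimethyl-5-{2-[(trimethylsilyl)methyl]prop-2-en-1-yl}-1,3-dioxolane-4-carbaldehyde | O=C[C@H]1OC(C)(C)O[C@@H]1CC(=C)C[Si](C)(C)C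
F5 | step 7 | tert-butyl carbonate of 8 at O3 | CC1(C)O[C@@H]2CC(=C)C[C@@H](OC(=O)OC(C)(C)C)[C@H]2O1
F6 | step 7 | bridged iodo carbonate, cyclic carbonate spanning the cis-diaxial O1 and O3 with an equatorial iodomethyl group at C1 and the 4,5-acetonide | CC1(C)O[C@@H]2C[C@](OC(=O)O3)(CI)C[C@@H]3[C@H]2O1
F7 | step 14 | 3,4,5-tris(benzyloxy)benzoyl chloride | ClC(=O)c1cc(OCc2ccccc2)c(OCc2ccccc2)c(OCc2ccccc2)c1
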